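Ring A of the flavone is cut across C4a–C5 and C8–C8a. C5, C6, C7 and C8, with the free C5–OH para to the C8–OMe and two methoxy groups between them, are the four carbons of dimethyl squarate. C4a=C8a is the C5=C6 bond of a ready-made 2-aryl-4H-pyran-4-one (rings B and C). In one thermal operation a cyclobutenone opens to a dienylketene, closes by 6π electrocyclization onto the pyranone and enolizes, giving the fully substituted ring A with the 5-OH and the three methyl ethers already differentiated. The precursor is a 2,3,4-trimethoxy-4-(4-oxopyran-2-yl)cyclobut-2-enone made from the C6-lithiated pyranone and the squarate.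

Key step: step 8

Remark: benzyl ethers protect the two ring B phenols because they should tolerate LiTMP, dilute TFA and 140 °C and leave last by hydrogenolysis without touching the methyl ethers. The hydroxyacetophenone used in one fallback is assumed to be purchasable.

Step 1
Reactants: 1 methyl 2,4-dihydroxybenzoate
Product: 2 methyl 2,4-bis(benzyloxy)benzoate
Conditions: BnBr (2.5 equiv), K2CO3 (3 equiv), DMF, 70 °C
Reagents that add atoms: benzyl bromide, BrCc1ccccc1
Why: Williamson etherification of both phenoxides, in which the hydrogen-bonded 2-OH reacts more slowly but is driven by excess benzyl bromide in warm DMF, leaves the methyl ester untouched.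

Step 2
Reactants: 2 methyl 2,4-bis(benzyloxy)benzoate
Product: 3 2,4-bis(benzyloxy)benzoic acid
Conditions: LiOH·H2O (4 equiv), THF/MeOH/H2O, 60 °C; then 1 M HCl to pH 2
Reagents that add atoms: lithium hydroxide, [Li+].[OH-]
Why: Ester saponification (acyl substitution by hydroxide) should be clean because aryl benzyl ethers are inert to aqueous base.

Step 3
Reactants: 3 2,4-bis(benzyloxy)benzoic acid
Product: 4 2,4-bis(benzyloxy)benzoyl chloride
Conditions: (COCl)2 (1.5 equiv), DMF (cat.), CH2Cl2, 0 °C to rt; evaporated and used crude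
Reagents that add atoms: oxalyl chloride, O=C(Cl)C(=O)Cl
Why: Acid chloride formation through the Vilsmeier-type chloroiminium species from catalytic DMF runs at or below room temperature, which the benzyl ethers should survive.

Step 4
Reactants: 4 2,4-bis(benzyloxy)benzoyl chloride; 5 (E)-4-methoxybut-3-en-2-one
Product: 7 (E)-1-[2,4-bis(benzyloxy)phenyl]-5-methoxypent-4-ene-1,3-dione, via lithium enolate 6 (not isolated)
Conditions: 5 (2.1 equiv), LiHMDS (2.1 equiv), THF, −78 °C; then 4 (1 equiv) in THF, −78 °C, 5–10 min; 1 M HCl; used crude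
Reagents that add atoms: none
Why: Kinetic deprotonation of the methyl group gives the cross-conjugated enolate 6, which should undergo Claisen-type C-acylation by the acid chloride at −78 °C, while the second equivalent of enolate takes up the acidic proton of the new 1,3-diketone and so suppresses double acylation.

Step 5
Reactants: 7 (E)-1-[2,4-bis(benzyloxy)phenyl]-5-methoxypent-4-ene-1,3-dione
Product: 8 2-[2,4-bis(benzyloxy)phenyl]-4H-pyran-4-one
Conditions: TFA (0.5 equiv), CH2Cl2, rt
Reagents that add atoms: none
Why: Acid-catalysed 6-endo oxa-Michael addition of the aryl ketone enol oxygen to the protonated β-methoxyenone, followed by elimination of methanol, is an established γ-pyrone synthesis, and aryl benzyl ethers should tolerate dilute TFA at room temperature.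

Step 6
Reactants: 8 2-[2,4-bis(benzyloxy)phenyl]-4H-pyran-4-one; 9 dimethyl squarate
Product: 11 racemic 4-{6-[2,4-bis(benzyloxy)phenyl]-4-oxo-4H-pyran-2-yl}-4-hydroxy-2,3-dimethoxycyclobut-2-en-1-one, via 6-lithiopyranone 10 (not isolated)
Conditions: 8 added slowly to LiTMP (1.1 equiv, from 2,2,6,6-tetramethylpiperidine and n-BuLi), THF, −78 °C, 15 min; cannulated into 9 (1.3 equiv), THF, −78 °C; sat. aq NH4Cl at −78 °C
Reagents that add atoms: none
Why: The sp2 C6–H next to the ring oxygen should be the most acidic proton of the γ-pyrone, as C2–H is in chromones, so the hindered non-nucleophilic amide should give vinyllithium 10 by directed deprotonation, which adds 1,2 to one of the two equivalent squarate carbonyls at −78 °C; the new carbinol carbon forms racemic, which does not matter because it becomes aromatic C8.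

Step 7
Reactants: 11 racemic 4-{6-[2,4-bis(benzyloxy)phenyl]-4-oxo-4H-pyran-2-yl}-4-hydroxy-2,3-dimethoxycyclobut-2-en-1-one
Product: 12 racemic 4-{6-[2,4-bis(benzyloxy)phenyl]-4-oxo-4H-pyran-2-yl}-2,3,4-trimethoxycyclobut-2-en-1-one
Conditions: MeI (excess), Ag2O (3 equiv), 4 Å MS, MeCN, rt, dark
Reagents that add atoms: iodomethane, CI
Why: Purdie-type O-methylation with MeI and Ag2O works under nearly neutral conditions on tertiary cyclobutenols and avoids a free alkoxide that could fragment the strained ring; the new methyl ether later steers the ring opening and arrives as the 8-OMe.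

Step 8
Reactants: 12 racemic 4-{6-[2,4-bis(benzyloxy)phenyl]-4-oxo-4H-pyran-2-yl}-2,3,4-trimethoxycyclobut-2-en-1-one
Product: 15 2-[2,4-bis(benzyloxy)phenyl]-5-hydroxy-6,7,8-trimethoxy-4H-chromen-4-one, via dienylketene 13 (not isolated), via cyclohexadienone 14 (not isolated)
Conditions: degassed p-xylene (0.01 M), 138 °C, Ar
Reagents that add atoms: none
Why: Proposed new method: heating should open the cyclobutenone by conrotatory 4π electrocyclic cleavage of its C1–C4 bond to dienylketene 13, whose ketene carbon then bonds to C5 of the pyranone in a thermal disrotatory 6π electrocyclization that closes ring A, and enolization of dienone 14, driven by aromatization and the hydrogen bond to the C4 carbonyl, gives the phenol. The closest known reaction type is the thermal ring expansion of squarate-derived 4-alkenyl-, 4-aryl- and 4-heteroaryl-4-alkoxycyclobutenones to monoprotected hydroquinones (Moore rearrangement); a free 4-oxopyran-2-yl group as the 2π component is the extension proposed here, and it is reasonable because pyranone C5 is the nucleophilic β-carbon of a vinylogous ester facing an electrophilic ketene carbon and the ring is only weakly aromatic, much like the furyl and enol ether partners that are known to close. No stereocenter remains, since the racemic quaternary carbon of 12 becomes aromatic C8 and the transient C4a center of 14 is lost on tautomerization. The step needs inward rotation of the pyranonyl group (torquoselectivity), which the stronger donor 4-OMe should secure by rotating outward, and it needs one regiochemistry of closure, which is secured because C5 is the only ring carbon next to the point of attachment, so the ketene oxygen must end as the 5-OH para to the 8-OMe.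

Step 9
Reactants: 15 2-[2,4-bis(benzyloxy)phenyl]-5-hydroxy-6,7,8-trimethoxy-4H-chromen-4-one
Product: 16 tamadone, 2-(2,4-dihydroxyphenyl)-5-hydroxy-6,7,8-trimethoxy-4H-chromen-4-one
Conditions: H2 (1 atm), 10% Pd/C, EtOAc/THF, rt
Reagents that add atoms: none
Why: Catalytic hydrogenolysis should cleave both benzyl aryl ethers under neutral conditions at 1 atm, under which the methyl ethers, the chelated 5-OH and the chromone C2=C3 bond are not expected to react.

Compound list
1 | methyl 2,4-dihydroxybenzoate | COC(=O)c1ccc(O)cc1O | starting material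
2 | methyl 2,4-bis(benzyloxy)benzoate | COC(=O)c1ccc(OCc2ccccc2)cc1OCc1ccccc1 | intermediate
3 | 2,4-bis(benzyloxy)benzoic acid | OC(=O)c1ccc(OCc2ccccc2)cc1OCc1ccccc1 | intermediate
4 | 2,4-bis(benzyloxy)benzoyl chloride | O=C(Cl)c1ccc(OCc2ccccc2)cc1OCc1ccccc1 | intermediate
5 | (E)-4-methoxybut-3-en-2-one | CO/C=C/C(C)=O | starting material
6 | lithium (E)-4-methoxybuta-1,3-dien-2-olate (kinetic enolate of 5) | [Li]OC(=C)/C=C/OC | intermediate
7 | (E)-1-[2,4-bis(benzyloxy)phenyl]-5-methoxypent-4-ene-1,3-dione (largely enolized) | CO/C=C/C(=O)CC(=O)c1ccc(OCc2ccccc2)cc1OCc1ccccc1 | intermediate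
8 | 2-[2,4-bis(benzyloxy)phenyl]-4H-pyran-4-one | O=c1ccoc(-c2ccc(OCc3ccccc3)cc2OCc2ccccc2)c1 | intermediate
9 | dimethyl squarate (3,4-dimethoxycyclobut-3-ene-1,2-dione) | COc1c(OC)c(=O)c1=O | starting material
10 | 2-[2,4-bis(benzyloxy)phenyl]-6-lithio-4H-pyran-4-one | [Li]c1cc(=O)cc(-c2ccc(OCc3ccccc3)cc2OCc2ccccc2)o1 | intermediate
11 | racemic 4-{6-[2,4-bis(benzyloxy)phenyl]-4-oxo-4H-pyran-2-yl}-4-hydroxy-2,3-dimethoxycyclobut-2-en-1-one | COC1=C(OC)C(O)(c2cc(=O)cc(-c3ccc(OCc4ccccc4)cc3OCc3ccccc3)o2)C1=O | intermediate
12 | racemic 4-{6-[2,4-bis(benzyloxy)phenyl]-4-oxo-4H-pyran-2-yl}-2,3,4-trimethoxycyclobut-2-en-1-one | COC1=C(OC)C(OC)(c2cc(=O)cc(-c3ccc(OCc4ccccc4)cc3OCc3ccccc3)o2)C1=O | intermediate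
13 | (Z)-4-{6-[2,4-bis(benzyloxy)phenyl]-4-oxo-4H-pyran-2-yl}-2,3,4-trimethoxybuta-1,3-dien-1-one (dienylketene, pyranonyl group cis to the ketene-bearing carbon) | O=C=C(OC)/C(OC)=C(OC)\c1cc(=O)cc(-c2ccc(OCc3ccccc3)cc2OCc2ccccc2)o1 | intermediate
14 | racemic 2-[2,4-bis(benzyloxy)phenyl]-6,7,8-trimethoxy-4aH-chromene-4,5-dione | COC1=C(OC)C(=O)C2C(=O)C=C(c3ccc(OCc4ccccc4)cc3OCc3ccccc3)OC2=C1OC | intermediate
15 | 2-[2,4-bis(benzyloxy)phenyl]-5-hydroxy-6,7,8-trimethoxy-4H-chromen-4-one | COc1c(OC)c(O)c2c(=O)cc(-c3ccc(OCc4ccccc4)cc3OCc3ccccc3)oc2c1OC | intermediate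
16 | tamadone, 2-(2,4-dihydroxyphenyl)-5-hydroxy-6,7,8-trimethoxy-4H-chromen-4-one | COc1c(OC)c(O)c2c(=O)cc(-c3ccc(O)cc3O)oc2c1OC | target

Total step count: 9
Longest linear sequence: 9 steps (1 to 16); 5 and 9 are bought and enter at steps 4 and 6.

Steps most likely to fail

1. Step 8. The dienylketene may not close onto the pyranone C5=C6 bond, which is less reactive than the alkenyl and furyl partners of the known reaction, and may instead dimerize or decompose. The fallback uses known chemistry, sets out from 4 and gives up the squarate disconnection. Acid chloride 4 acylates the phenol of 1-(2-hydroxy-3,4,5,6-tetramethoxyphenyl)ethan-1-one F1 (pyridine, DMAP cat., CH2Cl2) to give 2-acetyl-3,4,5,6-tetramethoxyphenyl 2,4-bis(benzyloxy)benzoate F2. Baker–Venkataraman acyl migration (KOH, pyridine, 50 °C) should then give 1-[2,4-bis(benzyloxy)phenyl]-3-(2-hydroxy-3,4,5,6-tetramethoxyphenyl)propane-1,3-dione F3. Acid-catalysed cyclodehydration (p-TsOH, toluene, reflux) closes ring C to 2-[2,4-bis(benzyloxy)phenyl]-5,6,7,8-tetramethoxy-4H-chromen-4-one F4. BCl3 with pentamethylbenzene (CH2Cl2, −78 to 0 °C) should remove both benzyl groups and, by chelation to the C4 carbonyl, only the peri 5-O-methyl group. The fallback comes back to the route at 16.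

2. Step 6. Metalation may occur at the wrong site (C3 of the pyranone or the aryl ring), or the lithiated pyranone may ring-open or add to unmetalated pyranone before it meets the squarate. The fallback sets out from 8 and separates regiocontrol from carbanion generation. Zincation with TMPZnCl·LiCl (THF, 25 °C, no Lewis acid) should give the stable {6-[2,4-bis(benzyloxy)phenyl]-4-oxo-4H-pyran-2-yl}zinc chloride F5, as it does at C2 of chromones. Iodinolysis (I2, THF) gives 2-[2,4-bis(benzyloxy)phenyl]-6-iodo-4H-pyran-4-one F6. Iodine–magnesium exchange (i-PrMgCl·LiCl, THF, −78 °C) generates {6-[2,4-bis(benzyloxy)phenyl]-4-oxo-4H-pyran-2-yl}magnesium chloride F7 without any amide base. F7 is added to 9 at −78 °C and quenched with NH4Cl. The fallback comes back to the route at 11.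

3. Step 7. Methylation of the hindered tertiary alcohol may be incomplete, or the carbinol may fragment by ring opening or retro-addition under the reaction conditions. The fallback sets out from 11 and reverses the order of methylation and ring expansion, so it relies on the hydroxy variant of step 8. Thermolysis of the free carbinol (degassed toluene or p-xylene, Ar), in which the hydroxyl group also rotates outward, should give the hydroquinone 2-[2,4-bis(benzyloxy)phenyl]-5,8-dihydroxy-6,7-dimethoxy-4H-chromen-4-one F8. F8 is kept under argon to prevent oxidation to the quinone. The 8-OH, which is not chelated, is then methylated selectively (MeI 1.05 equiv, K2CO3, acetone, Ar), while the 5-OH is held by its hydrogen bond to the C4 carbonyl. The fallback comes back to the route at 15.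

Further compounds
F1 | step 8 | 1-(2-hydroxy-3,4,5,6-tetramethoxyphenyl)ethan-1-one | CC(=O)c1c(O)c(OC)c(OC)c(OC)c1OC
F2 | step 8 | 2-acetyl-3,4,5,6-tetramethoxyphenyl 2,4-bis(benzyloxy)benzoate | CC(=O)c1c(OC(=O)c2ccc(OCc3ccccc3)cc2OCc2ccccc2)c(OC)c(OC)c(OC)c1OC
F3 | step 8 | 1-[2,4-bis(benzyloxy)phenyl]-3-(2-hydroxy-3,4,5,6-tetramethoxyphenyl)propane-1,3-dione | COc1c(OC)c(OC)c(C(=O)CC(=O)c2ccc(OCc3ccccc3)cc2OCc2ccccc2)c(O)c1OC
F4 | step 8 | 2-[2,4-bis(benzyloxy)phenyl]-5,6,7,8-tetramethoxy-4H-chromen-4-one | COc1c(OC)c(OC)c2c(=O)cc(-c3ccc(OCc4ccccc4)cc3OCc3ccccc3)oc2c1OC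
F5 | step 6 | {6-[2,4-bis(benzyloxy)phenyl]-4-oxo-4H-pyran-2-yl}zinc chloride | Cl[Zn]c1cc(=O)cc(-c2ccc(OCc3ccccc3)cc2OCc2ccccc2)o1
F6 | step 6 | 2-[2,4-bis(benzyloxy)phenyl]-6-iodo-4H-pyran-4-one | O=c1cc(I)oc(-c2ccc(OCc3ccccc3)cc2OCc2ccccc2)c1
F7 | step 6 | {6-[2,4-bis(benzyloxy)phenyl]-4-oxo-4H-pyran-2-yl}magnesium chloride | Cl[Mg]c1cc(=O)cc(-c2ccc(OCc3ccccc3)cc2OCc2ccccc2)o1
F8 | step 7 | 2-[2,4-bis(benzyloxy)phenyl]-5,8-dihydroxy-6,7-dimethoxy-4H-chromen-4-one | COc1c(OC)c(O)c2c(=O)cc(-c3ccc(OCc4ccccc4)cc3OCc3ccccc3)oc2c1O
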